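Weigh the two drains on the coupling partner before you trust any rate.

| setting | Thursday's | Sunday's | flask |
|---|---|---|---|
| left-handed substrate | 1 M | 1 M | 1.0 M |
| right-handed substrate | 1 M | 1 M | 1.0 M |
| coupling partner | 1.1 M | 0.55 M | 1.10 M |
| free catalyst | 99 mM | 99 mM | 99 mM |
| remark | the very flask that is asked about, followed so far | run made earlier |  |

- Thursday's (time / h: left-handed product / %, left-handed substrate / %): 0.200: 7.9, 38.1; 0.417: 14.2, 32.1; 1.00: 22.5, 23.5; 2.50: 30.3, 16.0
- Sunday's (time / h: left-handed product / %, left-handed substrate / %): 0.833: 11.9, 34.3; 2.00: 17.8, 27.4; 4.00: 19.3, 24.1; 6.00: 20.3, 25.3

(standard deviation of a reading: 0.5 percentage points)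

- free catalyst is single-handed; left-handed substrate and right-handed substrate are mirror images of each other, charged as a racemate, each of them at the stated concentration
- the earlier runs were read with a standard deviation of 0.5 percentage points
- steps that have been proposed: free catalyst + left-handed substrate <-> catalyst intermediate A; free catalyst + right-handed substrate <-> catalyst intermediate B; coupling partner + catalyst intermediate A -> free catalyst + left-handed product; coupling partner + catalyst intermediate B -> free catalyst + right-handed product; 2 coupling partner -> self-condensation product
- no earlier run changes the charge of free catalyst; that part of a forecast is a guess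
- what is bound to the catalyst counts as converted

- apparent order in free catalyst when 30 % of the left-handed substrate and right-handed substrate together are converted (percent change of the rate of making left-handed product for one percent more free catalyst charged)
- factor on the rate of making left-handed product when 30 % of the left-handed substrate and right-handed substrate together are converted if coupling partner is charged twice over

1. Slope. Thursday's flask, the one asked about, starts making left-handed product at about 0.790 M h⁻¹, read from its first point.

2. Rule. Take catalyst intermediate A as constant. Coupling then drains partner in proportion to c(coupling partner), and self-condensation drains it as the square. So coupling's share of the partner is c×/(c× + c). Added up, the product level is c× ln(1 + c0/c×), where c0 is the partner charged.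

3. Crossing. Sunday's flask reads 0.406 M of left-handed product from 0.55 M of partner. A short form of that logarithm then gives c× = 0.775 M, the crossing concentration: the c(coupling partner) at which both drains run equally.

4. Knee. Thursday's partner starts above c×, so self-condensation first takes 1.12 M h⁻¹ of partner. The crossing comes at 7.37 % product, near Thursday's first reading of 7.9 %.

5. Level. Thursday's curve bends toward 34.2 %.

6. At 30 % conversion. Count the catalyst charge as bound. That leaves 0.501 M of product and 0.207 M of partner, below c×. Twice the partner charge leaves 0.784 M, so I reckon a factor of 3.78. More catalyst raises c× and the bound amount together, so I reckon an order of 2.89.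

7. Forecast. It says “partner is lost to second-order self-condensation” and gives 1.9 and 3.1, both lower than my numbers.

8. Result. Thursday's flask gives 3.1 and 3.94, reached at 1.36 h.

    free catalyst + left-handed substrate ⇌ catalyst intermediate A (K = 16.0 L mol⁻¹, k = 18.2 L mol⁻¹ min⁻¹)
    free catalyst + right-handed substrate ⇌ catalyst intermediate B (K = 0.540 L mol⁻¹, k = 1.87 L mol⁻¹ min⁻¹)
    coupling partner + catalyst intermediate A → free catalyst + left-handed product (k = 0.163 L mol⁻¹ min⁻¹)
    coupling partner + catalyst intermediate B → free catalyst + right-handed product (k = 0.00330 L mol⁻¹ min⁻¹)
    2 coupling partner → self-condensation product (k = 0.00944 L mol⁻¹ min⁻¹)

Take self-condensation out of this flask and the simulated run shows the largest single effect on the order: it falls from 3.1 to 1.1. The c× = 0.775 M belongs to the actual flask; that run has no crossing. With that drain gone, the rule leaves 0.599 M of partner at this conversion instead of 0.207 M, a factor of 2.89. The simulated rate there is 3.25 times the actual one.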